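Atom numbers follow the target skeleton: ring A is the pyranone; ring B holds O8, C9, C18 and C19; ring C is C9–C10–C11–C12–C13–C17–C18; ring D is C12–C13=C14–C15–C16.

## Structural features

The target is a tetracycle. A 5,6-dimethyl-2-pyranone (ring A) is fused through its C3–C4 edge to a dihydropyran (ring B: O8, hemiketal C9, C18, methylene C19). Ring B is trans-fused at C9–C18 to a seven-membered carbocycle (ring C), which shares C12–C13 with a 4,4-dimethylcyclopentenone (ring D: C13=C14, C15=O, C16 with two methyl groups).

There are five stereocentres, (9S,10R,12R,17R,18R). C9 and C10 are adjacent, C12 is a fully substituted carbinol separated from C10 only by the C11 ketone, and C17 (methyl) and C18 are adjacent on the other side of ring C. In a ring projection the C12 and C9 hydroxyls are on one face, and the C10 hydroxyl and the C17 methyl on the other.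

The fragile groups are the hemiketal (its open form is a 2-hydroxy-1,3-dione that enolises and oxidises easily), the two α-ketol pairs around C11 (acyloin shift, epimerisation at C10), the O8–C9 bond β to the C11 carbonyl, and the enone. The real difficulty is the contiguous oxygenation C9–C12 on a seven-membered ring next to a quaternary carbinol flanked by the quaternary C16, together with the absolute configuration of C12.

C9, C10 and C18 can equilibrate through ring opening and enolisation; only C12 and C17 must be set irreversibly. The key step exploits the position of C12 between C11 and C13. With the other ring C substituents removed and C13=C14 opened, ring C is a mirror-symmetric 2,2-disubstituted cycloheptane-1,3-dione. Ring D is then a 3-oxobutan-2-yl side chain on C12, and choosing one of the two enantiotopic carbonyls fixes C12.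

## Logic of the disconnections

22 to 21: the two O–Si bonds at C10 and C12 are cut. The carbinols must be masked while the C9–C11 region is built, so every earlier intermediate is protected against ketol shifts. The forward cleavage must be buffered so that the hemiketal and the β-alkoxy ketone survive.

21 to 19 and 20: the C3–C19 and O8–C9 bonds of ring B are cut. C19 lies between a nucleophilic enol carbon of ring A and the α-carbon of the C9 ketone, which is a Michael retron, and the hemiketal then closes by itself. Rings A and B and three stereocentres disappear. The forward step must be mild enough for an exocyclic enone and must let C9, C18 and C10 settle by equilibration.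

19 to 18: the C10–O bond is cut. The C10=C11 enol ether that protected C11 becomes the site of hydroxylation, so no separate deprotection is needed. The oxidant must pick the one electron-rich alkene among four C=C bonds.

18 to 15: the C17–CH3 bond and the C18=C19 bond are cut. C17 and C18 are the β- and α-carbons of the C9 enone, so conjugate methylation and enolate trapping install both. This removes the C17 stereocentre and two carbons. The methyl group must enter at C17, not at C13 or C11, and from the face opposite the C12 silyl ether.

15 to 13: the C17=C18 unsaturation and the C11 enol silyl ether are removed. Without the mask, C10 would be an acidic position between two carbonyls and would quench the cuprate. C12 bears no hydrogen, so 13 can form only one bis-enol ether, and its terminal carbon is C18. Dehydrogenation must occur at C17–C18 only.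

13 to 12 to 10 to 8: the C9–O bond is cut. C9 is β to the C11 ketone, so it is reached through the C9=C10 enone, conjugate borylation and oxidation. This returns to a ring C without substituents. The C11 ketone can enolise only toward C10, and the ring D enone must stay untouched.

8 to 7: the C13=C14 bond is cut (aldol condensation retron). Ring D opens and the only stereocentre disappears, leaving an achiral triketone. The forward step must distinguish two enantiotopic carbonyls.

7 to 6 to 5: the C15 carbonyl is traced to a vinyl group (Wacker retron) and the silyl ether to the free carbinol. The silyl ether is kept in 7 because a free hydroxyl would open retro-aldol and ketol-shift pathways. The oxidation must give the methyl ketone at a neopentyl alkene.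

5 to 2 and 3, and 2 to 1: the C12–C16 bond is cut. A prenyl nucleophile reacting through its γ-carbon adds to the central carbonyl of the trione 4, which comes from 1 by diazo transfer and oxygen transfer. The quaternary C16 and the C12 oxygen are made in one operation from two commercial materials. The addition must occur at the central carbonyl only.

## Other disconnections considered

Alternative 1: The cut is at C10–C11 and C17–C18, so ring C is assembled from the diene A2 and the three-carbon unit of propargyl pivalate A3. In the forward step (DTBM-SEGPHOS)(AuCl)2 with AgSbF6 (monovalent gold) triggers a 1,2-pivalate shift to a vinyl carbenoid, which cyclopropanates the silyl enol ether end of A2. The cis-divinylcyclopropane then undergoes a Cope rearrangement to A1.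
- In its favour: it is convergent, and A1 already carries C9 at the ketone level (enol pivalate), a differentiated C11 oxygen and the C17 methyl stereocentre. The chosen route needs steps 6 to 10 for these features.
- Against it here: C12 arrives as an alkene carbon (C12=C13), so the tertiary carbinol and the C13=C14 enone must be made afterwards by face-selective oxidation and transposition next to the gem-dimethyl carbon. The C11 stereocentre is made only to be oxidised, A2 needs two defined exocyclic alkene geometries, and the cyclopropanation must be cis-selective.
- Comparison: on structure it is the better plan for C9, C11 and C17, and the worse for C12. On mechanism both rest on catalyst control, and the gold step has closer precedent for enol ethers than the amino-acid step has for a seven-membered dione, so it is at least equal. On step economy the chosen plan is probably shorter before the key step and longer after it.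

Alternative 2: The cut is at C10–C11 and C12–C13. In the forward step A5 loses acetate with Et3N and heat to give a 3-oxidopyrylium, which adds across its termini to the tethered dioxole and gives the oxa-bridged adduct A4.
- In its favour: rings C and D form together with oxygen on C9, C10, C11 and C12, and the C9 enone with C17=C18 is ready for conjugate methylation. The chosen plan reaches the equivalent compound 15 only after four further steps. The relative configuration at C10 to C13 is fixed by the tether, and later opening of the ether bridge from a C15 ketone would give the C13=C14 enone and the C10 hydroxyl at once.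
- Against it here: C11 arrives at the alcohol level and must later be oxidised next to the C10 hydroxyl. The absolute configuration is relayed from a C15 carbinol that is later destroyed, so A5 must be made enantioenriched. The cycloaddition must form the quaternary C12 next to C16.
- Comparison: on structure it is the better plan for oxygenation density. On mechanism it is a thermal, substrate-controlled pericyclic step whose relative stereochemistry is more predictable, but it offers no catalytic control of absolute configuration. On step economy it needs more steps before the key step and fewer after.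

Alternative 3: The cut is at C12–C13, which in the precursor A7 is a C11–C13 bond. In the forward step Al(OtBu)3 promotes an α-ketol shift in which the alkenyl carbon C13 migrates from the C11 carbinol to the C12 carbonyl. The six-membered dione ring contracts to ring D and the carbocycle expands to ring C, giving A6.
- In its favour: A6 is the complete ring C and D core with the C9 ketal already distinguished from the C11 ketone, the C17 methyl and the free C12 carbinol. This is more than compound 13 of the chosen route offers. A7 is a decalin of the kind made by annulation chemistry, and the suprafacial shift should transfer the C11 configuration to C12.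
- Against it here: the shift is an equilibrium whose direction depends on strain and chelation. C10 may migrate in place of C13, and the product is itself an unprotected α-ketol that can shift again. The C11 carbinol and C17 must be set beforehand.
- Comparison: on structure it is the better plan. On mechanism it relies on thermodynamic control, whereas the chosen plan uses an irreversible dehydration. On step economy it should need fewer steps after the key step, and the length of the route to A7 is open.

Key step: step 5

Assumptions:
- The sense of induction in step 5 is not asserted; whichever enantiomer of phenylalanine gives the (12R) product is used.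
- Centres that are later erased or that equilibrate (C9 in 11 and 12, C18 in 16 and 17, C10 in 19) are drawn without configuration.

## Route

Step 1
Reactants: 1 cycloheptane-1,3-dione
Product: 2 2-diazocycloheptane-1,3-dione
Conditions: p-ABSA, Et3N, MeCN, 0 °C to rt
Reagents that add atoms: 4-acetamidobenzenesulfonyl azide (CC(=O)Nc1ccc(cc1)S(=O)(=O)N=[N+]=[N-])
Why: Regitz diazo transfer to the acidic methylene between the two carbonyls marks C12 alone for oxidation.

Step 2
Reactants: 2 2-diazocycloheptane-1,3-dione; 3 prenyl bromide (1-bromo-3-methylbut-2-ene)
Product: 5 2-hydroxy-2-(2-methylbut-3-en-2-yl)cycloheptane-1,3-dione, via cycloheptane-1,2,3-trione 4 (not isolated)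
Conditions: DMDO, acetone, 0 °C; then 3, In powder, THF/H2O (1:1), rt
Reagents that add atoms: dimethyldioxirane (CC1(C)OO1)
Why: Oxygen transfer to the diazo carbon gives the vicinal trione with loss of nitrogen. Barbier-type indium allylation then attacks the most electrophilic central carbonyl through the γ-carbon of the prenyl metal, forming C12–C16 with the quaternary gem-dimethyl carbon.

Step 3
Reactants: 5 2-hydroxy-2-(2-methylbut-3-en-2-yl)cycloheptane-1,3-dione
Product: 6 2-(2-methylbut-3-en-2-yl)-2-(triethylsilyloxy)cycloheptane-1,3-dione
Conditions: TESOTf, 2,6-lutidine, CH2Cl2, −78 to 0 °C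
Reagents that add atoms: triethylsilyl trifluoromethanesulfonate (CC[Si](CC)(CC)OS(=O)(=O)C(F)(F)F)
Why: A silyl triflate with a hindered pyridine base silylates the congested tertiary carbinol. The ether blocks retro-aldol and ketol shift and prevents oxypalladation by the hydroxyl in step 4.

Step 4
Reactants: 6 2-(2-methylbut-3-en-2-yl)-2-(triethylsilyloxy)cycloheptane-1,3-dione
Product: 7 2-(2-methyl-3-oxobutan-2-yl)-2-(triethylsilyloxy)cycloheptane-1,3-dione (achiral)
Conditions: PdCl2 (10 mol%), CuCl (co-catalyst), O2 (1 atm), DMF/H2O (7:1), rt
Reagents that add atoms: water (O)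
Why: Tsuji–Wacker oxidation: Markovnikov hydroxypalladation of the monosubstituted alkene gives the methyl ketone (C15), as in the standard route from γ,δ-unsaturated ketones to 1,4-diketones. The neopentyl position should only slow it.

Step 5
Reactants: 7 2-(2-methyl-3-oxobutan-2-yl)-2-(triethylsilyloxy)cycloheptane-1,3-dione
Product: 8 (8aR)-1,1-dimethyl-8a-(triethylsilyloxy)-4,5,6,7-tetrahydroazulene-2,8(1H,8aH)-dione (C11 ketone, C13=C14 enone, 12R)
Conditions: phenylalanine (1.0 equiv; the enantiomer that gives 12R), 10-camphorsulfonic acid (0.5 equiv; matched enantiomer), DMF, 70 °C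
Reagents that add atoms: none
Why: The primary amine of phenylalanine condenses with the side-chain ketone (C15) and tautomerises to the enamine at C14, the only enolisable carbon of that ketone because C16 is quaternary, while the carboxylic acid, helped by the sulfonic acid, hydrogen-bonds to one of the two ring carbonyls. Aldol addition of C14 to that carbonyl (C13), loss of water and hydrolysis of the iminium ion give the C13=C14 enone and release the amino acid. The closest known reaction type is the Hajos–Parrish amino-acid-mediated desymmetrising aldol condensation of 2,2-disubstituted cycloalkane-1,3-diones, including its cyclopentenone-forming variant with 2-(2-oxopropyl) diones. Ring D closes in the 5-(enolendo)-exo-trig mode, since C14 and C15 of the enamine both end up inside the new ring; this mode is formally unfavourable for enolates but is the normal course of 1,4-diketone to cyclopentenone condensations and is helped here by the enamine and the gem-dimethyl group. The one new stereocentre, C12, is not itself bonded in the step: its configuration follows from which enantiotopic carbonyl is attacked, and that choice is made by the hydrogen-bonded, amino-acid-bound transition state (catalyst control). The step needs group selection between the mirror-related carbonyls and chemoselection for C14 over the ring α-carbons; an aldol of a ring enol (C10 or C17) onto C15 would give a bridged β-hydroxy ketone that cannot become a conjugated enone and stays reversible, so the irreversible dehydration to 8 should drain the mixture. The silyl ether keeps the C12 oxygen out of retro-aldol and ketol chemistry under the mildly acidic conditions.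

Step 6
Reactants: 8 bicyclic ene-dione (12R)
Product: 10 (8aR)-1,1-dimethyl-8a-(triethylsilyloxy)-4,5-dihydroazulene-2,8(1H,8aH)-dione (C9=C10 enone), via C10 trimethylsilyl enol ether 9 (not isolated)
Conditions: LiN(SiMe3)2, Me3SiCl, THF, −78 °C; then Pd(OAc)2, MeCN, rt
Reagents that add atoms: none
Why: Kinetic deprotonation can occur only at C10, the single α-methylene of the C11 ketone, and the ring D enone has no α'-hydrogen. Saegusa–Ito oxidation of the silyl enol ether (palladium enolate, β-hydride loss from C9) gives the C9=C10 enone.

Step 7
Reactants: 10 dienedione with C9=C10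
Product: 12 C9 alcohol (β-hydroxy ketone; C9 epimers), via C9 pinacolboronate 11 (not isolated)
Conditions: B2pin2, CuCl (5 mol%), DPEphos (5 mol%), NaOtBu (10 mol%), MeOH, THF, rt; then NaBO3·4H2O, THF/H2O, rt
Reagents that add atoms: sodium perborate ([Na+].[Na+].O[B-]1(O)OO[B-](O)(O)OO1)
Why: Copper-catalysed conjugate borylation adds boron to the unhindered β-carbon C9; the β-carbon of the ring D enone (C13) is fully substituted and next to the quaternary C12. Perborate then oxidises the C–B bond to the alcohol, whose configuration does not matter.

Step 8
Reactants: 12 C9 alcohol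
Product: 13 (8aR)-1,1-dimethyl-8a-(triethylsilyloxy)-4,5-dihydroazulene-2,6,8(1H,7H,8aH)-trione (C9/C11 1,3-dione, largely enolised)
Conditions: IBX, EtOAc, 75 °C
Reagents that add atoms: none
Why: IBX as a suspension in ethyl acetate oxidises β-hydroxy ketones to β-diketones and should not over-oxidise the doubly activated C10.

Step 9
Reactants: 13 C9/C11 dione
Product: 15 cross-conjugated dienone (C11 tert-butyldimethylsilyl enol ether C10=C11, C9 ketone, C17=C18, ring D enone, 12R), via bis-silyl dienol ether 14 (not isolated)
Conditions: TBSOTf (2.3 equiv), Et3N, CH2Cl2, −78 to 0 °C; then Pd(OAc)2, MeCN, rt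
Reagents that add atoms: tert-butyldimethylsilyl trifluoromethanesulfonate (CC(C)(C)[Si](C)(C)OS(=O)(=O)C(F)(F)F)
Why: Soft enolisation silylates both oxygens, and because C12 has no hydrogen the only possible bis-enol ether is C11(OSi)=C10–C9(OSi)=C18. Saegusa–Ito palladation at the terminal C18 and β-hydride loss from C17 give C17=C18 and release the C9 carbonyl. The remaining C11 enol ether masks C11 and removes the acidity of C10.

Step 10
Reactants: 15 cross-conjugated dienone
Product: 18 C18-methylene enone with C17 methyl (methyl anti to the C12 silyl ether, as in the target), via Mannich base 16 (not isolated), via trimethylammonium iodide 17 (not isolated)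
Conditions: Me2CuLi (MeLi, CuI), Et2O/THF, −78 to −40 °C; then CH2=NMe2 I, −78 to 0 °C; then MeI, rt; NaHCO3 (aq)
Reagents that add atoms: lithium dimethylcuprate ([Li+].C[Cu-]C); N,N-dimethylmethyleneiminium iodide, Eschenmoser's salt (C=[N+](C)C.[I-])
Why: Cuprate 1,4-addition goes to C17, the only unsubstituted β-carbon (C13 is fully substituted, C11 carries a siloxy donor), from the face opposite the pseudo-axial C12 silyl ether, which sets C17. The resulting C9 enolate is trapped at C18 in a Mannich reaction, and quaternisation followed by E1cB loss of trimethylamine gives the exocyclic enone.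

Step 11
Reactants: 18 C18-methylene enone
Product: 19 C10-(tert-butyldimethylsilyloxy) C9/C11 dione with C18 methylene (C10 epimers)
Conditions: DMDO, acetone/CH2Cl2, −40 to 0 °C
Reagents that add atoms: dimethyldioxirane (CC1(C)OO1)
Why: Rubottom oxidation: the electrophilic oxidant epoxidises the electron-rich C10=C11 enol ether in preference to the three electron-poor enone double bonds. Epoxide opening with 1,4-silyl shift gives the C10 silyl ether and the C11 ketone.

Step 12
Reactants: 19 C10-silyloxy dione; 20 4-hydroxy-5,6-dimethyl-2H-pyran-2-one
Product: 21 bis-silyl ether of the target (C10 tert-butyldimethylsilyl ether, C12 triethylsilyl ether; 9S,10R,12R,17R,18R)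
Conditions: Et3N (10 mol%), MeCN, 0 °C to rt
Reagents that add atoms: none
Why: Michael addition of the pyranone enolate (C3) to the exocyclic methylene forms C3–C19, and the C4 hydroxyl then closes onto the C9 ketone to give the hemiketal. C18, C9 and C10 equilibrate by enolisation and ring opening and should settle in the trans-fused ring B/C with axial anomeric hydroxyl, C19 trans to the C17 methyl, and the C10 silyl ether anti to the oxygens on C9 and C12.

Step 13
Reactants: 21 bis-silyl ether of the target
Product: 22 CNP0525404.1 (9S,10R,12R,17R,18R)
Conditions: HF·pyridine, pyridine, THF, 0 °C to rt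
Reagents that add atoms: none
Why: Buffered fluoride cleaves both silyl ethers without the base that would cause retro-Michael opening, ketol shift or epimerisation at C10.

## Compound list

1 | cycloheptane-1,3-dione | O=C1CCCCC(=O)C1 | starting material
2 | 2-diazocycloheptane-1,3-dione | O=C1CCCCC(=O)C1=[N+]=[N-] | intermediate
3 | prenyl bromide | CC(C)=CCBr | starting material
4 | cycloheptane-1,2,3-trione | O=C1CCCCC(=O)C1=O | intermediate
5 | 2-hydroxy-2-(2-methylbut-3-en-2-yl)cycloheptane-1,3-dione | C=CC(C)(C)C1(O)C(=O)CCCCC1=O | intermediate
6 | 2-(2-methylbut-3-en-2-yl)-2-(triethylsilyloxy)cycloheptane-1,3-dione | C=CC(C)(C)C1(O[Si](CC)(CC)CC)C(=O)CCCCC1=O | intermediate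
7 | 2-(2-methyl-3-oxobutan-2-yl)-2-(triethylsilyloxy)cycloheptane-1,3-dione | CC(=O)C(C)(C)C1(O[Si](CC)(CC)CC)C(=O)CCCCC1=O | intermediate
8 | (8aR)-1,1-dimethyl-8a-(triethylsilyloxy)-4,5,6,7-tetrahydroazulene-2,8(1H,8aH)-dione | C1CC(=O)[C@@]2(O[Si](CC)(CC)CC)C(=CC(=O)C2(C)C)CC1 | intermediate
9 | C10=C11 trimethylsilyl enol ether of 8 | C1C=C(O[Si](C)(C)C)[C@@]2(O[Si](CC)(CC)CC)C(=CC(=O)C2(C)C)CC1 | intermediate
10 | (8aR)-1,1-dimethyl-8a-(triethylsilyloxy)-4,5-dihydroazulene-2,8(1H,8aH)-dione (C9=C10 enone) | C1=CC(=O)[C@@]2(O[Si](CC)(CC)CC)C(=CC(=O)C2(C)C)CC1 | intermediate
11 | C9 pinacolboronate of the C11 ketone (C9 epimers) | CC1(C)OB(OC1(C)C)C1CC(=O)[C@@]2(O[Si](CC)(CC)CC)C(=CC(=O)C2(C)C)CC1 | intermediate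
12 | C9 alcohol, β-hydroxy ketone (C9 epimers) | OC1CC(=O)[C@@]2(O[Si](CC)(CC)CC)C(=CC(=O)C2(C)C)CC1 | intermediate
13 | C9/C11 dione (trione overall), 12R | O=C1CC(=O)[C@@]2(O[Si](CC)(CC)CC)C(=CC(=O)C2(C)C)CC1 | intermediate
14 | C9,C11-bis(tert-butyldimethylsilyl) dienol ether (C10=C11, C9=C18) | CC(C)(C)[Si](C)(C)OC1=CC(O[Si](C)(C)C(C)(C)C)=CCC2=CC(=O)C(C)(C)[C@@]12O[Si](CC)(CC)CC | intermediate
15 | cross-conjugated dienone: C11 silyl enol ether, C9 ketone, C17=C18 | CC(C)(C)[Si](C)(C)OC1=CC(=O)C=CC2=CC(=O)C(C)(C)[C@@]12O[Si](CC)(CC)CC | intermediate
16 | Mannich base: C17 methyl, C18 dimethylaminomethyl (C18 epimers) | CC(C)(C)[Si](C)(C)OC1=CC(=O)C(CN(C)C)[C@@H](C)C2=CC(=O)C(C)(C)[C@@]12O[Si](CC)(CC)CC | intermediate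
17 | trimethylammonium iodide of 16 | CC(C)(C)[Si](C)(C)OC1=CC(=O)C(C[N+](C)(C)C)[C@@H](C)C2=CC(=O)C(C)(C)[C@@]12O[Si](CC)(CC)CC.[I-] | intermediate
18 | C18-methylene enone: C17 methyl anti to C12 silyl ether, C11 silyl enol ether | CC(C)(C)[Si](C)(C)OC1=CC(=O)C(=C)[C@@H](C)C2=CC(=O)C(C)(C)[C@@]12O[Si](CC)(CC)CC | intermediate
19 | C10-(tert-butyldimethylsilyloxy) C9/C11 dione with C18 methylene (C10 epimers) | CC(C)(C)[Si](C)(C)OC1C(=O)C(=C)[C@@H](C)C2=CC(=O)C(C)(C)[C@@]2(O[Si](CC)(CC)CC)C1=O | intermediate
20 | 4-hydroxy-5,6-dimethyl-2H-pyran-2-one | Cc1oc(=O)cc(O)c1C | starting material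
21 | target bis-silyl ether (C10 OTBS, C12 OTES) | Cc1oc(=O)c2c(c1C)O[C@]1(O)[C@H](O[Si](C)(C)C(C)(C)C)C(=O)[C@@]3(O[Si](CC)(CC)CC)C(=CC(=O)C3(C)C)[C@H](C)[C@H]1C2 | intermediate
22 | CNP0525404.1 | Cc1oc(=O)c2c(c1C)O[C@]1(O)[C@H](O)C(=O)[C@@]3(O)C(=CC(=O)C3(C)C)[C@H](C)[C@H]1C2 | target

## Step count and least certain steps

Total: 13 steps. Longest linear sequence: 13 steps (1 to 22); 20 is purchased.

Step 5 (key step). The enamine may form slowly at the neopentyl methyl ketone, and the amino acid may discriminate poorly between the two ring carbonyls. Prolonged heating may also lead to retro-Claisen opening of the dione or loss of the silyl group. The fallback separates the stereo-determining event from ring closure; it sets out from 6 and returns at 8. One ring carbonyl of 6 would be reduced by desymmetrising asymmetric transfer hydrogenation (RuCl(p-cymene)[(S,S)-TsDPEN] or its enantiomer, HCO2H/Et3N) to the hydroxy ketone F1. Tsuji–Wacker oxidation would give the methyl ketone F2. Aldol condensation onto the only remaining ring carbonyl (pyrrolidine, AcOH) would give the hydroxy enone F3, and Dess–Martin oxidation of the C11 carbinol would give 8.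

Step 9. A third enolisation at C17 of the ring D enone may cause over-silylation, palladation may occur at C10, or the C11 silyl group may be lost in the acetic acid released. The fallback builds the masked dione one oxygen at a time; it sets out from 10 and returns at 15. The boronate 11 would be isolated and converted with TBSOTf/Et3N into the silyl enol ether allylboronate F4. Oxidation with NaBO3 would give the allylic alcohol F5, and MnO2 would give the β-silyloxy enone F6. Deprotonation at C18 (LiN(SiMe3)2) and PhSeBr would give the selenide F7, and H2O2 would give 15 by selenoxide elimination.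

Step 10. The methyl group may be delivered to the wrong face of C17, or the cuprate may undergo addition–elimination at C11. The fallback reverses the order of bond formation at C17; it sets out from 15 and returns at 16. Me2CuLi/Me3SiCl would give the silyl enol ether with the unwanted C17 configuration, F8, and Pd(OAc)2 would turn it into the 17-methyl dienone F9. Conjugate hydride transfer from [(Ph3P)CuH]6 would then place hydrogen on the face the methyl group had preferred, which gives the required C17 configuration. Trapping with Eschenmoser's salt would give 16.

Step 12. The exocyclic double bond may isomerise into the ring or the enone may oligomerise before the pyranone adds, and equilibration at C10, C18 and C9 may end on another diastereomer. The fallback forms ring B by an inverse-demand hetero-Diels–Alder reaction and introduces the C10 oxygen afterwards; it sets out from 15 and returns at 22. Me2CuLi/Me3SiCl would give the C9 trimethylsilyl enol ether F10. The quinone methide made in situ from 20 and paraformaldehyde (dioxane, 90 °C) would add to the C9=C18 enol ether face opposite the C17 methyl to give the cycloadduct F11. Rubottom oxidation (DMDO) of its C10=C11 enol ether, with C9 locked as a mixed ketal, would give F12. HF·pyridine would remove all silyl groups and let the hemiketal settle to 22.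

## Further compounds

F1 | step 5 | 3-hydroxy-2-(2-methylbut-3-en-2-yl)-2-(triethylsilyloxy)cycloheptan-1-one (C11 carbinol, either epimer) | OC1CCCCC(=O)[C@@]1(O[Si](CC)(CC)CC)C(C)(C)C=C
F2 | step 5 | 3-hydroxy-2-(2-methyl-3-oxobutan-2-yl)-2-(triethylsilyloxy)cycloheptan-1-one | OC1CCCCC(=O)[C@@]1(O[Si](CC)(CC)CC)C(C)(C)C(C)=O
F3 | step 5 | C11 alcohol of 8 (ring D enone closed) | OC1CCCCC2=CC(=O)C(C)(C)[C@@]12O[Si](CC)(CC)CC
F4 | step 9 | C11 tert-butyldimethylsilyl enol ether bearing the C9 pinacolboronate | CC(C)(C)[Si](C)(C)OC1=CC(B3OC(C)(C)C(C)(C)O3)CCC2=CC(=O)C(C)(C)[C@@]12O[Si](CC)(CC)CC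
F5 | step 9 | C9 allylic alcohol with C11 silyl enol ether | CC(C)(C)[Si](C)(C)OC1=CC(O)CCC2=CC(=O)C(C)(C)[C@@]12O[Si](CC)(CC)CC
F6 | step 9 | β-silyloxy enone: C11 silyl enol ether, C9 ketone | CC(C)(C)[Si](C)(C)OC1=CC(=O)CCC2=CC(=O)C(C)(C)[C@@]12O[Si](CC)(CC)CC
F7 | step 9 | C18 phenylselenide of F6 | CC(C)(C)[Si](C)(C)OC1=CC(=O)C([Se]c3ccccc3)CC2=CC(=O)C(C)(C)[C@@]12O[Si](CC)(CC)CC
F8 | step 10 | C9 trimethylsilyl enol ether with 17-epi methyl | CC(C)(C)[Si](C)(C)OC1=CC(O[Si](C)(C)C)=C[C@H](C)C2=CC(=O)C(C)(C)[C@@]12O[Si](CC)(CC)CC
F9 | step 10 | 17-methyl C17=C18 dienone | CC(C)(C)[Si](C)(C)OC1=CC(=O)C=C(C)C2=CC(=O)C(C)(C)[C@@]12O[Si](CC)(CC)CC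
F10 | step 12 | C9 trimethylsilyl enol ether with C17 methyl as in the target | CC(C)(C)[Si](C)(C)OC1=CC(O[Si](C)(C)C)=C[C@@H](C)C2=CC(=O)C(C)(C)[C@@]12O[Si](CC)(CC)CC
F11 | step 12 | hetero-Diels–Alder adduct: ring B closed, C9 trimethylsilyl ketal, C10=C11 silyl enol ether | Cc1oc(=O)c2c(c1C)O[C@@]1(O[Si](C)(C)C)C=C(O[Si](C)(C)C(C)(C)C)[C@@]3(O[Si](CC)(CC)CC)C(=CC(=O)C3(C)C)[C@H](C)[C@H]1C2
F12 | step 12 | tris-silyl tetracycle: C9 trimethylsilyl ketal, C10 OTBS, C11 ketone, C12 OTES | Cc1oc(=O)c2c(c1C)O[C@@]1(O[Si](C)(C)C)[C@H](O[Si](C)(C)C(C)(C)C)C(=O)[C@@]3(O[Si](CC)(CC)CC)C(=CC(=O)C3(C)C)[C@H](C)[C@H]1C2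
A1 | alternative 1 | hydroazulene triene: C9 enol pivalate, C11 silyl ether, C12=C13, C17 methyl, C15 dioxolane | CC(C)(C)C(=O)OC1=C[C@@H](O[Si](C)(C)C(C)(C)C)C2=C(CC3(OCCO3)C2(C)C)[C@H](C)C1
A2 | alternative 1 | cyclopentane diene: exocyclic ethylidene (C13=C17), exocyclic silyl enol ether (C12=C11), C15 dioxolane, C16 gem-dimethyl | C/C=C1\CC2(OCCO2)C(C)(C)/C1=C/O[Si](C)(C)C(C)(C)C
A3 | alternative 1 | propargyl pivalate | C#CCOC(=O)C(C)(C)C
A4 | alternative 2 | oxa-bridged (5+2) adduct: C10–O–C13 bridge, C11/C12 acetonide, C9 enone | O=C1[C@H]2[C@H]3OC(C)(C)O[C@@]3(C(C)(C)[C@H](O[Si](C)(C)C(C)(C)C)C4)[C@]4(O2)C=C1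
A5 | alternative 2 | 6-acetoxy-2H-pyran-3(6H)-one tethered at C13 to a 2,2-dimethyl-1,3-dioxole | CC(=O)OC1(C[C@@H](O[Si](C)(C)C(C)(C)C)C(C)(C)C2=COC(C)(C)O2)C=CC(=O)CO1
A6 | alternative 3 | hydroazulene ketol: C11 ketone, C12 carbinol, C9 dioxolane, C17 methyl | O1CCOC12CC(=O)[C@@]3(O)C(=CC(=O)C3(C)C)[C@H](C)C2
A7 | alternative 3 | decalin ketol dione: C11 carbinol bonded to C13, C12 and C15 ketones, C9 dioxolane | C[C@@H]1CC2(OCCO2)C[C@]3(O)C(=O)C(C)(C)C(=O)C=C13
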